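Ring B is built from a 2-pyrone. Four contiguous ring B carbons, C6 (pentyl), C1 (carboxyl), C2 (oxygen) and C3 (H), are carried in as C6, C5, C4 and C3 of benzyl 4-(benzyloxy)-2-oxo-6-pentyl-2H-pyran-5-carboxylate, made from a 3-oxooctanoate and malonyl dichloride. In one operation, cycloaddition of 1,1-bis(trimethylsilyloxy)ethene followed by loss of CO2 and silanol supplies C4 and C5, closes ring B and delivers the C4 oxygen, para to the carboxyl, as the only free phenol. That phenol is either methylated and debenzylated to give the ring A acid or acylated by this acid, so both rings derive from one intermediate; a final hydrogenolysis liberates the target.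

Key step: step 5

Remark: the target has no stereocentre, so no stereocontrol is needed; the two bridgehead centres of the transient cycloadduct 10 form as a racemate and vanish on aromatisation.

Step 1
Reactants: 1 methyl 3-oxooctanoate
Product: 2 benzyl 3-oxooctanoate
Conditions: BnOH (1.1 equiv), DMAP (0.2 equiv), PhMe, reflux (MeOH distilled off)
Reagents that add atoms: benzyl alcohol, OCc1ccccc1
Why: DMAP-catalysed transesterification of a β-keto ester, driven to the benzyl ester by removal of methanol.

Step 2
Reactants: 2 benzyl 3-oxooctanoate; 3 malonyl dichloride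
Product: 5 benzyl 4-hydroxy-2-oxo-6-pentyl-2H-pyran-5-carboxylate, via acyclic acid chloride 4 (not isolated)
Conditions: 3 (1.1 equiv), CH2Cl2, 0 °C to rt, then 40 °C (HCl swept out with N2)
Reagents that add atoms: none
Why: Condensation of a β-keto ester with malonyl dichloride: C-acylation at the doubly activated C2 gives 4, whose ketone enol oxygen is acylated by the second acid chloride to close the 4-hydroxy-2-pyrone, with pentyl on C6 and the ester on C5.

Step 3
Reactants: 5 benzyl 4-hydroxy-2-oxo-6-pentyl-2H-pyran-5-carboxylate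
Product: 6 benzyl 4-(benzyloxy)-2-oxo-6-pentyl-2H-pyran-5-carboxylate
Conditions: BnOH (1.2 equiv), PPh3 (1.3 equiv), DIAD (1.3 equiv), THF, 0 °C to rt
Reagents that add atoms: benzyl alcohol, OCc1ccccc1
Why: Mitsunobu etherification of the acidic 4-hydroxy-2-pyrone (a vinylogous acid) should alkylate O4 under neutral conditions and avoid the C3-benzylation that base and a benzyl halide can cause.

Step 4
Reactants: 7 trimethylsilyl acetate
Product: 9 1,1-bis(trimethylsilyloxy)ethene, via lithium enolate 8 (not isolated)
Conditions: LDA (commercial solution, 1.05 equiv), THF, −78 °C; TMSCl (1.1 equiv), −78 °C to rt; pentane, filtration, distillation at reduced pressure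
Reagents that add atoms: chlorotrimethylsilane, C[Si](C)(C)Cl
Why: Deprotonation of the silyl ester at low temperature and O-silylation of enolate 8 (silyl ketene acetal formation) should give the bis-silyl ketene acetal, which is kept and used under strictly anhydrous conditions.

Step 5
Reactants: 6 benzyl 4-(benzyloxy)-2-oxo-6-pentyl-2H-pyran-5-carboxylate; 9 1,1-bis(trimethylsilyloxy)ethene
Product: 13 benzyl 2-(benzyloxy)-4-hydroxy-6-pentylbenzoate, via bridged lactone cycloadduct 10 (not isolated), via cyclohexadiene bis-silyl acetal 11 (not isolated), via aryl trimethylsilyl ether 12 (not isolated)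
Conditions: 9 (4 equiv), PhMe, sealed tube, 120 to 140 °C; then 1 M aq HCl, THF, rt
Reagents that add atoms: none
Why: Proposed new method: the C5 ester and the lactone carbonyl lower the LUMO of pyrone 6, so the electron-rich ketene acetal 9 should add across C3 and C6 in an inverse-electron-demand Diels-Alder reaction, its CH2 bonding to C6 (β to the ester, δ to the lactone carbonyl) and its acetal carbon to C3; bridged lactone 10 then expels CO2 by a retro-[4+2] reaction, diene 11 aromatises by 1,2-elimination of trimethylsilanol, and aryl silyl ether 12 is cleaved in the acidic work-up. The closest known reaction type is the cycloaddition of 2-pyrone-5-carboxylates with 1,1-dialkoxyethenes, which gives 4-alkoxybenzoates after loss of CO2 and alcohol; neither a bis-silyl ketene acetal nor a 4-alkoxy-6-alkyl pyrone has been shown in it. Ring B is closed by an intermolecular [4+2] cycloaddition that forms both new ring bonds (ring B C5-C6 and C3-C4), so no separate cyclisation mode applies. No stereocentre survives, since the racemic bridgehead centres of 10 are erased on aromatisation. The step needs regioselectivity, which the C5 ester secures by making C6 the electrophilic terminus, so that the new oxygen ends para to the carboxyl and is the only one set free. The 4-benzyloxy donor and the C6 pentyl group should slow the cycloaddition, hence the sealed-tube temperature and the excess of 9, part of which is consumed by the silanol released.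

Step 6
Reactants: 13 benzyl 2-(benzyloxy)-4-hydroxy-6-pentylbenzoate
Product: 14 benzyl 2-(benzyloxy)-4-methoxy-6-pentylbenzoate
Conditions: MeI (1.5 equiv), K2CO3 (2 equiv), acetone, reflux
Reagents that add atoms: iodomethane, CI
Why: Williamson etherification of the only free phenol; the benzyl ester and benzyl ether are inert to these conditions.

Step 7
Reactants: 14 benzyl 2-(benzyloxy)-4-methoxy-6-pentylbenzoate
Product: 15 2-hydroxy-4-methoxy-6-pentylbenzoic acid
Conditions: H2 (1 atm), 10% Pd/C, EtOAc, rt
Reagents that add atoms: none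
Why: Catalytic hydrogenolysis should cleave the benzyl ester and the benzyl aryl ether and leave the methyl ether, giving the ring A hydroxy acid at room temperature without decarboxylation.

Step 8
Reactants: 15 2-hydroxy-4-methoxy-6-pentylbenzoic acid; 13 benzyl 2-(benzyloxy)-4-hydroxy-6-pentylbenzoate
Product: 17 benzyl 2-(benzyloxy)-4-[(2-hydroxy-4-methoxy-6-pentylbenzoyl)oxy]-6-pentylbenzoate, via mixed trifluoroacetic anhydride 16 (not isolated)
Conditions: 15 (1.0 equiv), 13 (1.0 equiv), TFAA (4 equiv), PhMe, rt; aq NaHCO3 work-up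
Reagents that add atoms: none
Why: Mixed-anhydride esterification as used for depsides: trifluoroacetic anhydride activates the hindered, electron-rich acid as 16, which acylates the single free phenol of 13, while the hydrogen-bonded 2-OH of 15 is a poor nucleophile and any phenolic trifluoroacetate is lost on aqueous work-up.

Step 9
Reactants: 17 benzyl 2-(benzyloxy)-4-[(2-hydroxy-4-methoxy-6-pentylbenzoyl)oxy]-6-pentylbenzoate
Product: 18 perlatolic acid
Conditions: H2 (1 atm), 10% Pd/C, EtOAc, rt
Reagents that add atoms: none
Why: Catalytic hydrogenolysis should remove the benzyl ester and the benzyl ether of ring B while the diaryl ester link and the methyl ether are untouched.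

Compound list
1 | methyl 3-oxooctanoate | CCCCCC(=O)CC(=O)OC | starting material
2 | benzyl 3-oxooctanoate | CCCCCC(=O)CC(=O)OCc1ccccc1 | intermediate
3 | malonyl dichloride | O=C(Cl)CC(=O)Cl | starting material
4 | benzyl 2-(3-chloro-3-oxopropanoyl)-3-oxooctanoate (racemic, enolisable, not isolated) | CCCCCC(=O)C(C(=O)OCc1ccccc1)C(=O)CC(=O)Cl | intermediate
5 | benzyl 4-hydroxy-2-oxo-6-pentyl-2H-pyran-5-carboxylate | CCCCCC1=C(C(=O)OCc2ccccc2)C(O)=CC(=O)O1 | intermediate
6 | benzyl 4-(benzyloxy)-2-oxo-6-pentyl-2H-pyran-5-carboxylate | CCCCCC1=C(C(=O)OCc2ccccc2)C(OCc2ccccc2)=CC(=O)O1 | intermediate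
7 | trimethylsilyl acetate | CC(=O)O[Si](C)(C)C | starting material
8 | lithium 1-(trimethylsilyloxy)ethen-1-olate (not isolated) | [Li+].[O-]C(=C)O[Si](C)(C)C | intermediate
9 | 1,1-bis(trimethylsilyloxy)ethene | C=C(O[Si](C)(C)C)O[Si](C)(C)C | intermediate
10 | benzyl 5-(benzyloxy)-3-oxo-1-pentyl-8,8-bis(trimethylsilyloxy)-2-oxabicyclo[2.2.2]oct-5-ene-6-carboxylate (racemic, not isolated) | CCCCCC12CC(O[Si](C)(C)C)(O[Si](C)(C)C)C(C(=O)O1)C(OCc1ccccc1)=C2C(=O)OCc1ccccc1 | intermediate
11 | benzyl 6-(benzyloxy)-2-pentyl-4,4-bis(trimethylsilyloxy)cyclohexa-1,5-diene-1-carboxylate (not isolated) | CCCCCC1=C(C(=O)OCc2ccccc2)C(OCc2ccccc2)=CC(O[Si](C)(C)C)(O[Si](C)(C)C)C1 | intermediate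
12 | benzyl 2-(benzyloxy)-6-pentyl-4-(trimethylsilyloxy)benzoate (not isolated) | CCCCCc1cc(O[Si](C)(C)C)cc(OCc2ccccc2)c1C(=O)OCc1ccccc1 | intermediate
13 | benzyl 2-(benzyloxy)-4-hydroxy-6-pentylbenzoate | CCCCCc1cc(O)cc(OCc2ccccc2)c1C(=O)OCc1ccccc1 | intermediate
14 | benzyl 2-(benzyloxy)-4-methoxy-6-pentylbenzoate | CCCCCc1cc(OC)cc(OCc2ccccc2)c1C(=O)OCc1ccccc1 | intermediate
15 | 2-hydroxy-4-methoxy-6-pentylbenzoic acid | CCCCCc1cc(OC)cc(O)c1C(=O)O | intermediate
16 | 2-hydroxy-4-methoxy-6-pentylbenzoic trifluoroacetic anhydride (not isolated) | CCCCCc1cc(OC)cc(O)c1C(=O)OC(=O)C(F)(F)F | intermediate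
17 | benzyl 2-(benzyloxy)-4-[(2-hydroxy-4-methoxy-6-pentylbenzoyl)oxy]-6-pentylbenzoate | CCCCCc1cc(OC(=O)c2c(O)cc(OC)cc2CCCCC)cc(OCc2ccccc2)c1C(=O)OCc1ccccc1 | intermediate
18 | perlatolic acid, 2-hydroxy-4-[(2-hydroxy-4-methoxy-6-pentylbenzoyl)oxy]-6-pentylbenzoic acid | CCCCCc1cc(OC(=O)c2c(O)cc(OC)cc2CCCCC)cc(O)c1C(=O)O | target

Total step count: 9.
Longest linear sequence: 8 steps (steps 1, 2, 3, 5, 6, 7, 8 and 9, from 1 to 18); step 4 is a one-step side branch.

Steps most likely to fail

Step 5 (proposed new method). The cycloaddition may not start at a temperature that the ketene acetal survives, because the C4 donor and the C6 pentyl group deactivate and shield the diene. The acetal may also add in Michael fashion with silyl transfer instead of closing the ring, or be used up by protodesilylation. The fallback uses known chemistry and sets out from 2.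
- The sodium enolate of 2 (NaH, THF) is C-acetoacetylated with diketene; the triketo ester cyclises by intramolecular aldol condensation and aromatises to benzyl 2,4-dihydroxy-6-pentylbenzoate F1.
- One portion of F1 is methylated at the non-chelated 4-OH (MeI, K2CO3, acetone) to benzyl 2-hydroxy-4-methoxy-6-pentylbenzoate F2, and hydrogenolysis (H2, Pd/C) of F2 comes back to the route at 15.
- Acid 15 is then coupled with the remaining F1 under the conditions of step 8, the chelated 2-OH of F1 staying free, to give benzyl 2-hydroxy-4-[(2-hydroxy-4-methoxy-6-pentylbenzoyl)oxy]-6-pentylbenzoate F3.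
- Hydrogenolysis of F3 comes back to the route at 18.

Step 2. The 4-hydroxypyrone may react further with a second molecule of malonyl dichloride across C3 and O4, the dichloride may self-condense to tar, and the HCl may erode the benzyl ester. The fallback sets out from 2 and separates the two bond formations.
- The magnesium enolate of 2 (MgCl2, pyridine, CH2Cl2, 0 °C) is C-acylated with methyl 3-chloro-3-oxopropanoate to give 1-benzyl 5-methyl 2-hexanoyl-3-oxopentanedioate F4.
- Enol lactonisation of F4 with loss of methanol (DBU, PhMe, reflux) comes back to the route at 5.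

Step 8. The unprotected hydroxy acid may acylate itself, may decarboxylate in the acidic medium, or may react too slowly because the activated carbonyl is flanked by two ortho substituents. The fallback sets out from 14 and uses a protected acid chloride.
- The benzyl ester of 14 is saponified with the benzyl ether retained (KOH, DMSO/H2O, 90 °C) to give 2-(benzyloxy)-4-methoxy-6-pentylbenzoic acid F5.
- Oxalyl chloride with catalytic DMF in CH2Cl2 gives 2-(benzyloxy)-4-methoxy-6-pentylbenzoyl chloride F6.
- Acylation of 13 with F6 (Et3N, DMAP, CH2Cl2) gives benzyl 2-(benzyloxy)-4-{[2-(benzyloxy)-4-methoxy-6-pentylbenzoyl]oxy}-6-pentylbenzoate F7.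
- Hydrogenolysis of all three benzyl groups of F7 (H2, Pd/C, EtOAc) comes back to the route at 18.

Further compounds
F1 | step 5 | benzyl 2,4-dihydroxy-6-pentylbenzoate | CCCCCc1cc(O)cc(O)c1C(=O)OCc1ccccc1
F2 | step 5 | benzyl 2-hydroxy-4-methoxy-6-pentylbenzoate | CCCCCc1cc(OC)cc(O)c1C(=O)OCc1ccccc1
F3 | step 5 | benzyl 2-hydroxy-4-[(2-hydroxy-4-methoxy-6-pentylbenzoyl)oxy]-6-pentylbenzoate | CCCCCc1cc(OC(=O)c2c(O)cc(OC)cc2CCCCC)cc(O)c1C(=O)OCc1ccccc1
F4 | step 2 | 1-benzyl 5-methyl 2-hexanoyl-3-oxopentanedioate | CCCCCC(=O)C(C(=O)OCc1ccccc1)C(=O)CC(=O)OC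
F5 | step 8 | 2-(benzyloxy)-4-methoxy-6-pentylbenzoic acid | CCCCCc1cc(OC)cc(OCc2ccccc2)c1C(=O)O
F6 | step 8 | 2-(benzyloxy)-4-methoxy-6-pentylbenzoyl chloride | CCCCCc1cc(OC)cc(OCc2ccccc2)c1C(=O)Cl
F7 | step 8 | benzyl 2-(benzyloxy)-4-{[2-(benzyloxy)-4-methoxy-6-pentylbenzoyl]oxy}-6-pentylbenzoate | CCCCCc1cc(OC(=O)c2c(OCc3ccccc3)cc(OC)cc2CCCCC)cc(OCc2ccccc2)c1C(=O)OCc1ccccc1
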